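(The readings are simulated for an exercise.)

Every Q charged stands at any moment as Q, as Z or in an unseen rest, and the three add up to the charge. The birch run, with Q down to 34.1% and Z at 14.5% at its last reading, gives 22.0% for the Z share, the part of the consumed Q that is found as Z, which the field calls selectivity.

| flask | Q | X | J | remark | time |
|---|---|---|---|---|---|
| birch | 0.050 M | 12 mM (held) | 2.2 mol% | run made earlier |  |
| flask | 0.050 M | 12 mM (held) | 1.1 mol% |  | 4.0 min |

birch run (percent of the Q charged)

| time / s | Z / % | Q / % |
|---|---|---|
| 10.0 | 3.9 | 92.4 |
| 20.0 | 8.3 | 75.4 |
| 30.0 | 8.5 | 61.1 |
| 50.0 | 14.5 | 34.1 |

(standard deviation of a reading: 1 percentage point)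

- the analysis behind the earlier runs scatters by 1 percentage point, standard deviation
- at the start none of X is in solution
- L is what X becomes in solution
- no earlier run changes the charge of J; that part of a forecast is a guess

- how much Z there is at 4.0 min, in percent of the Q charged
- concentration of L in solution at 4.0 min, in percent of saturation

The birch Z share reads 51.3% at 10.0 s, so it fell as Z rose, though the early reading carries much of the scatter. The last birch readings of Q fall with a time constant of 34.3 s. The flask has half the J, and if that constant doubles, its time spans 3.50 constants. Its Q is therefore taken as consumed, and its final Z equals its share.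

Two extreme versions of the flask can be solved in the head. If J speeds both routes alike, the clock stretches, the share stays, and Z ends at 22.0%. If J speeds the Z route and leaves the rest running as before, the share falls with the loading, to 11.0%. This reckoning places the flask between these, and the share that fell as Z rose points above the middle, 16.5%. This placing is a guess, as no earlier run changes J.

The forecast gives 17% of Z and 96% of saturation for L, holding that “L consumption is small and L is nearly saturated”. The flask gives 18.5% and 99.7%.

    X ⇌ L, rate k1*(csat - [L]) (kL = 0.0456 /s)
    Q + L + J → J + Z (k = 6030 /M²/s)
    Q + Z → G (k = 2.02 /M/s)

With 0% of Q left, the flask's Z share is 18.5%, inside the window and above its middle. The main reason it stands so low is the loss of Q + Z to G: the flask ends at 18.5% of Z with that step and at 99.4% with it struck out. For the neighbour flask with 0.44 mol% of J, the window runs from 4.40% to 22.0%, and with 0.81% of its Q left, its Z share comes to 11.6%.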